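**Strategy.** Everything rests on cutting the cyclobutane bond C1–C9 and the pyran bond C8–O (caryophyllane numbering) to return to an eleven-membered ring C1–C11. The step exploits that the ring-fusion atoms C1 and C9 are 1,4-related through C11–C10 across that ring and that spiro C8 is the oxygen-bearing pyran carbon: one cationic relay C1 → C9 → C8 → O closes the cyclobutane (and thereby the nine-membered ring) and the pyran and sets C1, C8 and C9 together. Its precursor is a (2E,8E)-cycloundecadiene with an allylic acetate at C1, a C7/C10-cis C8=C9 alkene carrying the C-alkylated syncarpic enol arm, and a silyl-protected C5 alcohol.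

Key step: step 19

**Remarks on the chemistry**
- Locants: C1–C11 are the ring atoms, C15 is the CH2 between C8 and C1′, and C1′ is the isobutyl-bearing carbon. TIPS = triisopropylsilyl; TMSE = 2-(trimethylsilyl)ethyl; Syn(OTMSE) = 3,3,5,5-tetramethyl-4,6-dioxo-2-[2-(trimethylsilyl)ethoxy]cyclohex-1-en-1-yl; Syn(OH) = its 2-hydroxy analogue.
- Corrected descriptor: the cascade needs C7 and C10 cis on the C8=C9 alkene. Because the C15 arm outranks C7 under the CIP rules, this geometry is (8E); a (Z) alkene would lead to the C8 epimer.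
- Improved precursor, C5: C5 passes through the cascade as a TIPS ether, not as a ketone. A C5 carbonyl would place an acidic, allylic C4–H next to the cation, opening elimination to a dienone and acid-induced conjugation that destroys the allylic acetate. The ketone is unveiled in step 21.
- Improved precursor, C1: the acetate is drawn (1R), the epimer in which it leaves anti to the incoming C9. The (1S) epimer can react only through the fully free cation. Both epimers from step 16 share that cation and are carried on together.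
- Improved precursor, C4 and C5: both are set in step 2 under reagent control, sit beside the allyl cation, and are erased later, so either ring diastereomer is available by the same route.

Step 1
Reactants: 1 (S)-4-(trimethylsilyl)but-3-yn-2-ol
Product: 2 (S)-4-(trimethylsilyl)but-3-yn-2-yl methanesulfonate
Conditions: MsCl, Et3N, CH2Cl2, −78 → 0 °C
Reagents that add atoms: methanesulfonyl chloride, CS(=O)(=O)Cl
Why: O-sulfonylation of a secondary propargylic alcohol leaves the C–O bond intact, so the (S) centre is retained.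

Step 2
Reactants: 2 (S)-4-(trimethylsilyl)but-3-yn-2-yl methanesulfonate; 3 acrolein
Product: 5 (3S,4R)-4-methyl-6-(trimethylsilyl)hex-1-en-5-yn-3-ol, via allenylzinc 4 (not isolated)
Conditions: Pd(OAc)2 (5 mol%), PPh3 (5 mol%), Et2Zn (3 equiv), THF, −78 → −20 °C
Reagents that add atoms: none
Why: Zerovalent palladium displaces the mesylate anti (SN2′) and transmetalation gives an axially chiral allenylzinc that adds to the aldehyde through a cyclic SE2′ transition state (propargylation of an aldehyde with a chiral allenylmetal); chirality transfer should set C4 as (R) and the closed transition state the anti C5 (S) carbinol.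

Step 3
Reactants: 5 (3S,4R)-4-methyl-6-(trimethylsilyl)hex-1-en-5-yn-3-ol
Product: 6 (3S,4R)-4-methyl-3-[(triisopropylsilyl)oxy]-6-(trimethylsilyl)hex-1-en-5-yne (fragment W)
Conditions: TIPSOTf, 2,6-lutidine, CH2Cl2, 0 °C
Reagents that add atoms: triisopropylsilyl triflate, CC(C)[Si](OS(=O)(=O)C(F)(F)F)(C(C)C)C(C)C
Why: Silylation of a secondary alcohol with a silyl triflate; TIPS is chosen because it has to survive fluoride in step 18 and acid in step 19.

Step 4
Reactants: 7 3-methylbutanal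
Product: 8 (E)-5-methylhex-2-enal
Conditions: Ph3P=CHCHO, toluene, 80 °C
Reagents that add atoms: (triphenylphosphoranylidene)acetaldehyde, O=CC=P(c1ccccc1)(c1ccccc1)c1ccccc1
Why: Wittig olefination with a stabilised formyl ylide is E-selective and stops at the enal, which is less electrophilic than the saturated aldehyde.

Step 5
Reactants: 8 (E)-5-methylhex-2-enal; 9 syncarpic acid
Product: 11 (4S)-4-isobutyl-6,6,8,8-tetramethyl-3,4-dihydro-2H-chromene-2,5,7(6H,8H)-trione, via lactol 10 (not isolated)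
Conditions: (R)-α,α-diphenylprolinol trimethylsilyl ether (20 mol%), CH2Cl2, rt; then PhI(OAc)2, TEMPO (10 mol%), rt
Reagents that add atoms: none
Why: Iminium-ion-catalysed Michael addition of a cyclic 1,3-dicarbonyl to an enal, the nucleophile entering the face of the E-iminium ion not shielded by the diarylsilyloxymethyl group of the (R)-catalyst, should set C1′ as (S); TEMPO-catalysed oxidation then converts the lactol into the enol lactone in the same flask.

Step 6
Reactants: 11 (4S)-4-isobutyl-6,6,8,8-tetramethyl-3,4-dihydro-2H-chromene-2,5,7(6H,8H)-trione; 12 methyl acetate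
Product: 14 methyl (5S)-7-methyl-3-oxo-5-Syn(OH)-octanoate, via lithium ester enolate 13 (not isolated)
Conditions: 12, LiN(iPr)2 (3.2 equiv), THF, −78 °C; then 11, −78 °C; aq. HCl to pH 4
Reagents that add atoms: none
Why: Crossed Claisen condensation in which the ester enolate attacks the enol lactone carbonyl, an activated acyl donor that expels the stabilised triketone enolate; the product is shielded from further addition as its enolate, and C1′ cannot undergo retro-Michael loss while the triketone is anionic.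

Step 7
Reactants: 14 methyl (5S)-7-methyl-3-oxo-5-Syn(OH)-octanoate
Product: 15 methyl (5S)-7-methyl-3-oxo-5-Syn(OTMSE)-octanoate
Conditions: Me3SiCH2CH2OH, PPh3, DIAD, THF, 0 °C
Reagents that add atoms: 2-(trimethylsilyl)ethanol, C[Si](C)(C)CCO
Why: Mitsunobu O-alkylation picks the strongly acidic triketone enol over the β-keto ester and masks it as a base-stable, fluoride-labile vinylogous ester.

Step 8
Reactants: 15 methyl (5S)-7-methyl-3-oxo-5-Syn(OTMSE)-octanoate
Product: 16 methyl (2Z,5S)-7-methyl-5-Syn(OTMSE)-3-{[(trifluoromethyl)sulfonyl]oxy}oct-2-enoate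
Conditions: Tf2O, sat. aq. LiOH, toluene, 5 °C
Reagents that add atoms: triflic anhydride, O=S(=O)(OS(=O)(=O)C(F)(F)F)C(F)(F)F
Why: O-sulfonylation of the lithium-chelated β-keto ester enolate gives the (Z)-enol triflate, which fixes C15 trans to the future C10.

Step 9
Reactants: 6 fragment W; 16 methyl (2Z,5S)-7-methyl-5-Syn(OTMSE)-3-{[(trifluoromethyl)sulfonyl]oxy}oct-2-enoate
Product: 18 methyl (2E,6S,7R)-7-methyl-3-[(2S)-4-methyl-2-Syn(OTMSE)-pentyl]-6-[(triisopropylsilyl)oxy]-9-(trimethylsilyl)non-2-en-8-ynoate, via B-alkyl-9-BBN 17 (not isolated)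
Conditions: 6, (9-BBN)2, THF, rt; then 16, Pd(dppf)Cl2 (5 mol%), AsPh3 (10 mol%), K3PO4, DMF/H2O, rt
Reagents that add atoms: none
Why: Hydroboration of the terminal alkene (the silylated alkyne is far slower towards 9-BBN) and B-alkyl Suzuki–Miyaura coupling with the activated enol triflate, which proceeds with retention, put C7 cis to C10 and so build the ring-cis C8=C9 geometry.

Step 10
Reactants: 18 methyl (2E,6S,7R)-7-methyl-3-[(2S)-4-methyl-2-Syn(OTMSE)-pentyl]-6-[(triisopropylsilyl)oxy]-9-(trimethylsilyl)non-2-en-8-ynoate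
Product: 19 methyl (2E,6S,7R)-7-methyl-3-[(2S)-4-methyl-2-Syn(OTMSE)-pentyl]-6-[(triisopropylsilyl)oxy]non-2-en-8-ynoate
Conditions: K2CO3, MeOH, rt
Reagents that add atoms: none
Why: Base-mediated protodesilylation of the alkynylsilane; the silyl ether, the methyl ester and the hindered vinylogous ester are left alone.

Step 11
Reactants: 19 methyl (2E,6S,7R)-7-methyl-3-[(2S)-4-methyl-2-Syn(OTMSE)-pentyl]-6-[(triisopropylsilyl)oxy]non-2-en-8-ynoate
Product: 21 methyl (2E,6S,7R,8E)-9-iodo-7-methyl-3-[(2S)-4-methyl-2-Syn(OTMSE)-pentyl]-6-[(triisopropylsilyl)oxy]nona-2,8-dienoate, via alkenylzirconocene chloride 20 (not isolated)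
Conditions: Cp2Zr(H)Cl, THF, rt; then I2, 0 °C
Reagents that add atoms: iodine, [I][I]
Why: Syn hydrozirconation of the terminal alkyne puts zirconium on the terminal carbon and iodinolysis with retention gives the (E)-vinyl iodide; the ester and the two shielded ring carbonyls should react much more slowly than the alkyne.

Step 12
Reactants: 21 methyl (2E,6S,7R,8E)-9-iodo-7-methyl-3-[(2S)-4-methyl-2-Syn(OTMSE)-pentyl]-6-[(triisopropylsilyl)oxy]nona-2,8-dienoate
Product: 22 (2E,6S,7R,8E)-9-iodo-7-methyl-3-[(2S)-4-methyl-2-Syn(OTMSE)-pentyl]-6-[(triisopropylsilyl)oxy]nona-2,8-dien-1-ol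
Conditions: iBu2AlH (2.2 equiv), CH2Cl2, −78 °C
Reagents that add atoms: none
Why: 1,2-Reduction of the enoate at low temperature; the vinylogous ester carbonyl and the ketone flanked by two quaternary carbons are sterically shielded.

Step 13
Reactants: 22 (2E,6S,7R,8E)-9-iodo-7-methyl-3-[(2S)-4-methyl-2-Syn(OTMSE)-pentyl]-6-[(triisopropylsilyl)oxy]nona-2,8-dien-1-ol
Product: 23 (2E,6S,7R,8E)-1-bromo-9-iodo-7-methyl-3-[(2S)-4-methyl-2-Syn(OTMSE)-pentyl]-6-[(triisopropylsilyl)oxy]nona-2,8-diene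
Conditions: CBr4, PPh3, CH2Cl2, −20 → 0 °C
Reagents that add atoms: carbon tetrabromide, BrC(Br)(Br)Br
Why: Appel bromination of a primary allylic alcohol under neutral conditions, without allylic transposition.

Step 14
Reactants: 24 2-methylpropanal
Product: 25 N-cyclohexyl-2-methylpropan-1-imine
Conditions: cyclohexylamine, MgSO4, CH2Cl2, rt
Reagents that add atoms: cyclohexylamine, NC1CCCCC1
Why: Condensation of an aldehyde with a primary amine to the aldimine.

Step 15
Reactants: 23 (2E,6S,7R,8E)-1-bromo-9-iodo-7-methyl-3-[(2S)-4-methyl-2-Syn(OTMSE)-pentyl]-6-[(triisopropylsilyl)oxy]nona-2,8-diene; 25 N-cyclohexyl-2-methylpropan-1-imine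
Product: 28 (4E,8S,9R,10E)-11-iodo-2,2,9-trimethyl-5-[(2S)-4-methyl-2-Syn(OTMSE)-pentyl]-8-[(triisopropylsilyl)oxy]undeca-4,10-dienal, via lithium aza-enolate 26 (not isolated), via alkylated imine 27 (not isolated)
Conditions: 25, LiN(iPr)2, THF, 0 °C; then 23, −78 → 0 °C; then AcOH/NaOAc/H2O, rt
Reagents that add atoms: water, O
Why: Metalloenamine (aza-enolate) alkylation by SN2 displacement of the primary allylic bromide forms C10–C11 and the quaternary C11, and buffered hydrolysis releases the non-enolisable C1 aldehyde.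

Step 16
Reactants: 28 (4E,8S,9R,10E)-11-iodo-2,2,9-trimethyl-5-[(2S)-4-methyl-2-Syn(OTMSE)-pentyl]-8-[(triisopropylsilyl)oxy]undeca-4,10-dienal
Product: 29 (1R,2E,4R,5S,8E)-4,11,11-trimethyl-8-[(2S)-4-methyl-2-Syn(OTMSE)-pentyl]-5-[(triisopropylsilyl)oxy]cycloundeca-2,8-dien-1-ol
Conditions: CrCl2 (10 equiv), NiCl2 (2 mol%), DMSO/THF, rt, 2 mM, slow addition
Reagents that add atoms: none
Why: Nozaki–Hiyama–Kishi macrocyclisation, in which oxidative addition of the (E)-vinyl iodide to zerovalent nickel, transmetalation to trivalent chromium with retention and chemoselective addition to the aldehyde close the eleven-membered ring at C1–C2; both C1 epimers are expected and taken on, the (1R) epimer being drawn.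

Step 17
Reactants: 29 (1R,2E,4R,5S,8E)-4,11,11-trimethyl-8-[(2S)-4-methyl-2-Syn(OTMSE)-pentyl]-5-[(triisopropylsilyl)oxy]cycloundeca-2,8-dien-1-ol
Product: 30 (1R,2E,4R,5S,8E)-4,11,11-trimethyl-8-[(2S)-4-methyl-2-Syn(OTMSE)-pentyl]-5-[(triisopropylsilyl)oxy]cycloundeca-2,8-dien-1-yl acetate
Conditions: Ac2O, pyridine, DMAP (cat.), CH2Cl2, rt
Reagents that add atoms: acetic anhydride, CC(=O)OC(C)=O
Why: DMAP-catalysed acylation of the hindered allylic alcohol.

Step 18
Reactants: 30 (1R,2E,4R,5S,8E)-4,11,11-trimethyl-8-[(2S)-4-methyl-2-Syn(OTMSE)-pentyl]-5-[(triisopropylsilyl)oxy]cycloundeca-2,8-dien-1-yl acetate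
Product: 31 (1R,2E,4R,5S,8E)-8-[(2S)-4-methyl-2-Syn(OH)-pentyl]-4,11,11-trimethyl-5-[(triisopropylsilyl)oxy]cycloundeca-2,8-dien-1-yl acetate
Conditions: Bu4NF, AcOH (1:1), THF, 0 °C
Reagents that add atoms: none
Why: Fluoride-induced β-elimination cleaves the 2-(trimethylsilyl)ethyl vinylogous ester much faster than fluoride attacks the hindered secondary TIPS ether, and the acetic acid buffer protects the acetate.

Step 19
Reactants: 31 (1R,2E,4R,5S,8E)-8-[(2S)-4-methyl-2-Syn(OH)-pentyl]-4,11,11-trimethyl-5-[(triisopropylsilyl)oxy]cycloundeca-2,8-dien-1-yl acetate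
Product: 32 (1R,2E,4R,5S,8S,9S,4′S)-4′-isobutyl-4,6′,6′,8′,8′,11,11-heptamethyl-5-[(triisopropylsilyl)oxy]-3′,4′-dihydrospiro[bicyclo[7.2.0]undec-2-ene-8,2′-chromene]-5′,7′(6′H,8′H)-dione
Conditions: TfOH (5 mol%), (CF3)2CHOH/CH2Cl2 (1:4), −40 → −10 °C, 2 mM; then Et3N
Reagents that add atoms: none
Why: Proposed new method: triflic acid in hexafluoroisopropanol should ionise the allylic acetate to the W-shaped (E,E) allyl cation C1–C2–C3; the C8=C9 π bond, which sits 1,4 to C1 through C11–C10, then bonds C9 to C1 (4-exo with respect to the alkene, Markovnikov, charge moved to tertiary C8), splitting the eleven-membered ring into a cyclobutane fused to an (E)-cyclononene, and the enol oxygen closes onto C8 in a six-membered ring closure that keeps the enol C=C inside the new pyran. The nearest known chemistry is the acid-promoted addition of allyl cations to alkenes that gives vinylcyclobutanes and the enzymatic humulyl-to-caryophyllyl cyclisation; a transannular version started from an allylic acetate and ended by an internal oxygen nucleophile has not been shown. C1 is set by attack of C9 on the face opposite the departing (1R)-acetate, C9 by the trans ring fusion that follows from the crossed, face-to-face arrangement of the E-allyl unit and the alkene, and C8 by anti capture of the σ-delocalised cyclobutylcarbinyl cation, which converts the C7/C10-cis alkene geometry into the (8S,9S) relationship; the ring stereocentres C4 and C5 beside the cation and C1′ in the tether decide which face of the macrocycle reacts. Bonding at C1 and not at C3 is secured by geometry, since closure at C3 of the E,E cation would place a trans double bond in a six- or seven-membered ring, and capture by oxygen is favoured over proton loss and cyclobutane ring expansion by the short tether, the acidity of the enol and the absence of an acidic C4–H (C5 is a silyl ether).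

Step 20
Reactants: 32 the C5 TIPS ether of the spiro-chromene
Product: 33 (1R,2E,4R,5S,8S,9S,4′S)-5-hydroxy-4′-isobutyl-4,6′,6′,8′,8′,11,11-heptamethyl-3′,4′-dihydrospiro[bicyclo[7.2.0]undec-2-ene-8,2′-chromene]-5′,7′(6′H,8′H)-dione
Conditions: Bu4NF, THF, rt → 40 °C
Reagents that add atoms: none
Why: Fluoride desilylation of the secondary TIPS ether; the chromene enol ether, the ring ketone and the alkene are inert to fluoride.

Step 21
Reactants: 33 the C5 alcohol
Product: 35 (1R,3Z,8S,9S,4′S)-4′-isobutyl-4,6′,6′,8′,8′,11,11-heptamethyl-3′,4′-dihydrospiro[bicyclo[7.2.0]undec-3-ene-8,2′-chromene]-5,5′,7′(6′H,8′H)-trione, via β,γ-unsaturated ketone 34 (not isolated)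
Conditions: Dess–Martin periodinane, CH2Cl2, 0 °C → rt; then DBU, rt
Reagents that add atoms: none
Why: Dess–Martin oxidation gives the β,γ-unsaturated C5 ketone, and DBU moves the strained (E)-C2=C3 alkene into conjugation through the dienolate (protonation at C2); the (Z)-C3=C4 enone is the thermodynamic isomer in the nine-membered ring, and C4 is erased here as planned.

Step 22
Reactants: 35 the (3Z)-enone
Product: 36 tomentodione P
Conditions: NaBH4, CeCl3·7H2O, MeOH, −78 °C
Reagents that add atoms: none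
Why: Luche reduction, a cerium-assisted 1,2-reduction of the enone in which hydride is expected to enter from the outer face of the folded nine-membered ring to give the (5S)-alcohol; the shielded ring ketone and the vinylogous ester should not be reduced at −78 °C.

**Compound list**

1 | (S)-4-(trimethylsilyl)but-3-yn-2-ol | C[C@H](O)C#C[Si](C)(C)C | starting material
2 | (S)-4-(trimethylsilyl)but-3-yn-2-yl methanesulfonate | C[C@H](OS(C)(=O)=O)C#C[Si](C)(C)C | intermediate
3 | acrolein | C=CC=O | starting material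
4 | (aR)-ethyl[1-(trimethylsilyl)buta-1,2-dien-1-yl]zinc (allenylzinc) | [H]C(C)=[C@]=C([Zn]CC)[Si](C)(C)C | intermediate
5 | (3S,4R)-4-methyl-6-(trimethylsilyl)hex-1-en-5-yn-3-ol | C=C[C@H](O)[C@H](C)C#C[Si](C)(C)C | intermediate
6 | (3S,4R)-4-methyl-3-[(triisopropylsilyl)oxy]-6-(trimethylsilyl)hex-1-en-5-yne (fragment W) | C=C[C@H](O[Si](C(C)C)(C(C)C)C(C)C)[C@H](C)C#C[Si](C)(C)C | intermediate
7 | 3-methylbutanal | CC(C)CC=O | starting material
8 | (E)-5-methylhex-2-enal | CC(C)C/C=C/C=O | intermediate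
9 | syncarpic acid | CC1(C)C(=O)CC(=O)C(C)(C)C1=O | starting material
10 | (4S)-2-hydroxy-4-isobutyl-6,6,8,8-tetramethyl-3,4-dihydro-2H-chromene-5,7(6H,8H)-dione (lactol, both anomers) | OC1C[C@H](CC(C)C)C2=C(O1)C(C)(C)C(=O)C(C)(C)C2=O | intermediate
11 | (4S)-4-isobutyl-6,6,8,8-tetramethyl-3,4-dihydro-2H-chromene-2,5,7(6H,8H)-trione (enol lactone) | O=C1C[C@H](CC(C)C)C2=C(O1)C(C)(C)C(=O)C(C)(C)C2=O | intermediate
12 | methyl acetate | COC(C)=O | starting material
13 | lithium 1-methoxyethen-1-olate | [Li]OC(=C)OC | intermediate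
14 | methyl (5S)-7-methyl-3-oxo-5-Syn(OH)-octanoate | COC(=O)CC(=O)C[C@H](CC(C)C)C1=C(O)C(C)(C)C(=O)C(C)(C)C1=O | intermediate
15 | methyl (5S)-7-methyl-3-oxo-5-Syn(OTMSE)-octanoate | COC(=O)CC(=O)C[C@H](CC(C)C)C1=C(OCC[Si](C)(C)C)C(C)(C)C(=O)C(C)(C)C1=O | intermediate
16 | methyl (2Z,5S)-7-methyl-5-Syn(OTMSE)-3-{[(trifluoromethyl)sulfonyl]oxy}oct-2-enoate | COC(=O)/C=C(\OS(=O)(=O)C(F)(F)F)C[C@H](CC(C)C)C1=C(OCC[Si](C)(C)C)C(C)(C)C(=O)C(C)(C)C1=O | intermediate
17 | 9-[(3S,4R)-4-methyl-3-[(triisopropylsilyl)oxy]-6-(trimethylsilyl)hex-5-yn-1-yl]-9-borabicyclo[3.3.1]nonane | B1(C2CCCC1CCC2)CC[C@H](O[Si](C(C)C)(C(C)C)C(C)C)[C@H](C)C#C[Si](C)(C)C | intermediate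
18 | methyl (2E,6S,7R)-7-methyl-3-[(2S)-4-methyl-2-Syn(OTMSE)-pentyl]-6-[(triisopropylsilyl)oxy]-9-(trimethylsilyl)non-2-en-8-ynoate | COC(=O)/C=C(\CC[C@H](O[Si](C(C)C)(C(C)C)C(C)C)[C@H](C)C#C[Si](C)(C)C)C[C@H](CC(C)C)C1=C(OCC[Si](C)(C)C)C(C)(C)C(=O)C(C)(C)C1=O | intermediate
19 | methyl (2E,6S,7R)-7-methyl-3-[(2S)-4-methyl-2-Syn(OTMSE)-pentyl]-6-[(triisopropylsilyl)oxy]non-2-en-8-ynoate | COC(=O)/C=C(\CC[C@H](O[Si](C(C)C)(C(C)C)C(C)C)[C@H](C)C#C)C[C@H](CC(C)C)C1=C(OCC[Si](C)(C)C)C(C)(C)C(=O)C(C)(C)C1=O | intermediate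
20 | (E)-alkenylzirconocene chloride from 19 (Cp2ZrCl on the terminal carbon) | COC(=O)/C=C(\CC[C@H](O[Si](C(C)C)(C(C)C)C(C)C)[C@H](C)/C=C/[Zr](Cl)(C1C=CC=C1)C1C=CC=C1)C[C@H](CC(C)C)C1=C(OCC[Si](C)(C)C)C(C)(C)C(=O)C(C)(C)C1=O | intermediate
21 | methyl (2E,6S,7R,8E)-9-iodo-7-methyl-3-[(2S)-4-methyl-2-Syn(OTMSE)-pentyl]-6-[(triisopropylsilyl)oxy]nona-2,8-dienoate | COC(=O)/C=C(\CC[C@H](O[Si](C(C)C)(C(C)C)C(C)C)[C@H](C)/C=C/I)C[C@H](CC(C)C)C1=C(OCC[Si](C)(C)C)C(C)(C)C(=O)C(C)(C)C1=O | intermediate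
22 | (2E,6S,7R,8E)-9-iodo-7-methyl-3-[(2S)-4-methyl-2-Syn(OTMSE)-pentyl]-6-[(triisopropylsilyl)oxy]nona-2,8-dien-1-ol | OC/C=C(\CC[C@H](O[Si](C(C)C)(C(C)C)C(C)C)[C@H](C)/C=C/I)C[C@H](CC(C)C)C1=C(OCC[Si](C)(C)C)C(C)(C)C(=O)C(C)(C)C1=O | intermediate
23 | (2E,6S,7R,8E)-1-bromo-9-iodo-7-methyl-3-[(2S)-4-methyl-2-Syn(OTMSE)-pentyl]-6-[(triisopropylsilyl)oxy]nona-2,8-diene | BrC/C=C(\CC[C@H](O[Si](C(C)C)(C(C)C)C(C)C)[C@H](C)/C=C/I)C[C@H](CC(C)C)C1=C(OCC[Si](C)(C)C)C(C)(C)C(=O)C(C)(C)C1=O | intermediate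
24 | 2-methylpropanal | CC(C)C=O | starting material
25 | N-cyclohexyl-2-methylpropan-1-imine | CC(C)C=NC1CCCCC1 | intermediate
26 | lithium N-cyclohexyl-N-(2-methylprop-1-en-1-yl)amide (aza-enolate) | CC(C)=CN([Li])C1CCCCC1 | intermediate
27 | N-cyclohexyl imine of aldehyde 28 | C1CCCCC1N=CC(C)(C)C/C=C(\CC[C@H](O[Si](C(C)C)(C(C)C)C(C)C)[C@H](C)/C=C/I)C[C@H](CC(C)C)C1=C(OCC[Si](C)(C)C)C(C)(C)C(=O)C(C)(C)C1=O | intermediate
28 | (4E,8S,9R,10E)-11-iodo-2,2,9-trimethyl-5-[(2S)-4-methyl-2-Syn(OTMSE)-pentyl]-8-[(triisopropylsilyl)oxy]undeca-4,10-dienal | O=CC(C)(C)C/C=C(\CC[C@H](O[Si](C(C)C)(C(C)C)C(C)C)[C@H](C)/C=C/I)C[C@H](CC(C)C)C1=C(OCC[Si](C)(C)C)C(C)(C)C(=O)C(C)(C)C1=O | intermediate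
29 | (1R,2E,4R,5S,8E)-4,11,11-trimethyl-8-[(2S)-4-methyl-2-Syn(OTMSE)-pentyl]-5-[(triisopropylsilyl)oxy]cycloundeca-2,8-dien-1-ol (C1 epimer expected alongside) | C[C@@H]1/C=C/[C@@H](O)C(C)(C)C/C=C(C[C@H](CC(C)C)C2=C(OCC[Si](C)(C)C)C(C)(C)C(=O)C(C)(C)C2=O)\CC[C@@H]1O[Si](C(C)C)(C(C)C)C(C)C | intermediate
30 | acetate of 29 | C[C@@H]1/C=C/[C@@H](OC(C)=O)C(C)(C)C/C=C(C[C@H](CC(C)C)C2=C(OCC[Si](C)(C)C)C(C)(C)C(=O)C(C)(C)C2=O)\CC[C@@H]1O[Si](C(C)C)(C(C)C)C(C)C | intermediate
31 | (1R,2E,4R,5S,8E)-8-[(2S)-4-methyl-2-Syn(OH)-pentyl]-4,11,11-trimethyl-5-[(triisopropylsilyl)oxy]cycloundeca-2,8-dien-1-yl acetate (cascade precursor) | C[C@@H]1/C=C/[C@@H](OC(C)=O)C(C)(C)C/C=C(C[C@H](CC(C)C)C2=C(O)C(C)(C)C(=O)C(C)(C)C2=O)\CC[C@@H]1O[Si](C(C)C)(C(C)C)C(C)C | intermediate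
32 | (1R,2E,4R,5S,8S,9S,4′S)-4′-isobutyl-4,6′,6′,8′,8′,11,11-heptamethyl-5-[(triisopropylsilyl)oxy]-3′,4′-dihydrospiro[bicyclo[7.2.0]undec-2-ene-8,2′-chromene]-5′,7′(6′H,8′H)-dione (cascade product) | C[C@@H]1/C=C/[C@@H]2[C@H](CC2(C)C)[C@]2(CC[C@@H]1O[Si](C(C)C)(C(C)C)C(C)C)C[C@H](CC(C)C)C1=C(O2)C(C)(C)C(=O)C(C)(C)C1=O | intermediate
33 | (1R,2E,4R,5S,8S,9S,4′S)-5-hydroxy analogue of 32 | C[C@@H]1/C=C/[C@@H]2[C@H](CC2(C)C)[C@]2(CC[C@@H]1O)C[C@H](CC(C)C)C1=C(O2)C(C)(C)C(=O)C(C)(C)C1=O | intermediate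
34 | (1R,2E,4R,8S,9S,4′S)-4′-isobutyl-4,6′,6′,8′,8′,11,11-heptamethyl-3′,4′-dihydrospiro[bicyclo[7.2.0]undec-2-ene-8,2′-chromene]-5,5′,7′(6′H,8′H)-trione (β,γ-unsaturated ketone) | C[C@@H]1/C=C/[C@@H]2[C@H](CC2(C)C)[C@]2(CCC1=O)C[C@H](CC(C)C)C1=C(O2)C(C)(C)C(=O)C(C)(C)C1=O | intermediate
35 | (1R,3Z,8S,9S,4′S)-4′-isobutyl-4,6′,6′,8′,8′,11,11-heptamethyl-3′,4′-dihydrospiro[bicyclo[7.2.0]undec-3-ene-8,2′-chromene]-5,5′,7′(6′H,8′H)-trione | C/C1=C/C[C@@H]2[C@H](CC2(C)C)[C@]2(CCC1=O)C[C@H](CC(C)C)C1=C(O2)C(C)(C)C(=O)C(C)(C)C1=O | intermediate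
36 | tomentodione P, (1R,3Z,5S,8S,9S,4′S)-5-hydroxy-4′-isobutyl-4,6′,6′,8′,8′,11,11-heptamethyl-3′,4′-dihydrospiro[bicyclo[7.2.0]undec-3-ene-8,2′-chromene]-5′,7′(6′H,8′H)-dione | C/C1=C/C[C@@H]2[C@H](CC2(C)C)[C@]2(CC[C@@H]1O)C[C@H](CC(C)C)C1=C(O2)C(C)(C)C(=O)C(C)(C)C1=O | target

**Step count.** Total: 22 steps. Longest linear sequence: 18 steps (steps 4–13 and 15–22).

**Steps most likely to fail**

Step 19. The cation may lose a proton to a diene, pair the wrong faces of the allyl unit and the alkene (cis fusion or the wrong enantiomeric sense), or undergo cyclobutane ring expansion before oxygen capture. The fallback builds the spiro-chromene by known hetero-Diels–Alder chemistry and sets out from 9 and 7. Knoevenagel condensation gives 2-(3-methylbutylidene)-4,4,6,6-tetramethylcyclohexane-1,3,5-trione F1. Purchased (−)-β-caryophyllene F2 undergoes a Schenck ene reaction with singlet oxygen to the allylic hydroperoxide F3, which PPh3 reduces to (1R,3Z,5S,9S)-caryophylla-3,8(13)-dien-5-ol F4, separated from its regioisomers. Heating F1 with F4 in toluene gives the inverse-demand hetero-Diels–Alder adduct across the exocyclic C8=C15 alkene, and the route is rejoined at 36.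

Step 16. Intermolecular coupling and protonation of the alkenylchromium may outrun closure of the strained eleven-membered ring at the hindered aldehyde. The fallback closes the same bond from an alkenylzinc under ligand control and sets out from 19. Reduction with iBu2AlH gives the alkynyl allylic alcohol F5 and CBr4/PPh3 gives the bromide F6. Alkylation with 26 gives the imine F7 and buffered hydrolysis gives the ynal F8. Chemoselective hydroboration of the alkyne with dicyclohexylborane gives the alkenylborane F9. Boron-to-zinc exchange with Et2Zn gives the alkenyl(ethyl)zinc F10, which adds to the aldehyde at high dilution in the presence of 3-exo-(dimethylamino)isoborneol; the ligand also fixes C1. The route is rejoined at 29.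

Step 22. Hydride may be delivered to the wrong face of the enone, giving poor facial selectivity at C5. The fallback inverts the substrate-preferred epimer and sets out from 35. The same reduction gives the (5R)-alcohol F11, Mitsunobu esterification with 4-nitrobenzoic acid (PPh3, DIAD) gives the inverted (5S)-4-nitrobenzoate F12, and K2CO3 in MeOH releases 36.

Further compounds
F1 | step 19 | 2-(3-methylbutylidene)-4,4,6,6-tetramethylcyclohexane-1,3,5-trione | CC(C)CC=C1C(=O)C(C)(C)C(=O)C(C)(C)C1=O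
F2 | step 19 | (−)-β-caryophyllene (purchased) | C/C1=C\CCC(=C)[C@H]2CC(C)(C)[C@@H]2CC1
F3 | step 19 | (1R,3Z,5S,9S)-5-hydroperoxycaryophylla-3,8(13)-diene | C/C1=C/C[C@@H]2[C@H](CC2(C)C)C(=C)CC[C@@H]1OO
F4 | step 19 | (1R,3Z,5S,9S)-caryophylla-3,8(13)-dien-5-ol | C/C1=C/C[C@@H]2[C@H](CC2(C)C)C(=C)CC[C@@H]1O
F5 | step 16 | (2E,6S,7R)-7-methyl-3-[(2S)-4-methyl-2-Syn(OTMSE)-pentyl]-6-[(triisopropylsilyl)oxy]non-2-en-8-yn-1-ol | OC/C=C(\CC[C@H](O[Si](C(C)C)(C(C)C)C(C)C)[C@H](C)C#C)C[C@H](CC(C)C)C1=C(OCC[Si](C)(C)C)C(C)(C)C(=O)C(C)(C)C1=O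
F6 | step 16 | allylic bromide of F5 | BrC/C=C(\CC[C@H](O[Si](C(C)C)(C(C)C)C(C)C)[C@H](C)C#C)C[C@H](CC(C)C)C1=C(OCC[Si](C)(C)C)C(C)(C)C(=O)C(C)(C)C1=O
F7 | step 16 | N-cyclohexyl imine of F8 | C1CCCCC1N=CC(C)(C)C/C=C(\CC[C@H](O[Si](C(C)C)(C(C)C)C(C)C)[C@H](C)C#C)C[C@H](CC(C)C)C1=C(OCC[Si](C)(C)C)C(C)(C)C(=O)C(C)(C)C1=O
F8 | step 16 | (4E,8S,9R)-2,2,9-trimethyl-5-[(2S)-4-methyl-2-Syn(OTMSE)-pentyl]-8-[(triisopropylsilyl)oxy]undec-4-en-10-ynal | O=CC(C)(C)C/C=C(\CC[C@H](O[Si](C(C)C)(C(C)C)C(C)C)[C@H](C)C#C)C[C@H](CC(C)C)C1=C(OCC[Si](C)(C)C)C(C)(C)C(=O)C(C)(C)C1=O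
F9 | step 16 | (E)-alkenyl(dicyclohexyl)borane from F8 | O=CC(C)(C)C/C=C(\CC[C@H](O[Si](C(C)C)(C(C)C)C(C)C)[C@H](C)/C=C/B(C1CCCCC1)C1CCCCC1)C[C@H](CC(C)C)C1=C(OCC[Si](C)(C)C)C(C)(C)C(=O)C(C)(C)C1=O
F10 | step 16 | (E)-alkenyl(ethyl)zinc from F9 | O=CC(C)(C)C/C=C(\CC[C@H](O[Si](C(C)C)(C(C)C)C(C)C)[C@H](C)/C=C/[Zn]CC)C[C@H](CC(C)C)C1=C(OCC[Si](C)(C)C)C(C)(C)C(=O)C(C)(C)C1=O
F11 | step 22 | 5-epi-tomentodione P, the (5R)-alcohol | C/C1=C/C[C@@H]2[C@H](CC2(C)C)[C@]2(CC[C@H]1O)C[C@H](CC(C)C)C1=C(O2)C(C)(C)C(=O)C(C)(C)C1=O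
F12 | step 22 | (5S)-4-nitrobenzoate of tomentodione P | C/C1=C/C[C@@H]2[C@H](CC2(C)C)[C@]2(CC[C@@H]1OC(=O)c1ccc(cc1)[N+](=O)[O-])C[C@H](CC(C)C)C1=C(O2)C(C)(C)C(=O)C(C)(C)C1=O
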